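The route rests on cutting the ethano bridge between its outer CH2 and C1 of the 4-hydroxyphenyl ring. That CH2–CH2 unit is read as a hydroborated vinyl group on C7 of the chromene: among three C=C bonds only this one is monosubstituted, whereas the prenyl alkene on C6 is trisubstituted and the pyran C3=C4 bond is shielded by the C2 gem-dimethyl carbon. In one flask 9-BBN adds to the vinyl group of unprotected 7-ethenyl-2,2-dimethyl-6-prenyl-2H-chromen-5-ol and a B-alkyl Suzuki–Miyaura coupling with 4-iodophenol forges the CH2–aryl bond, joining both halves and releasing the target without protecting groups.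

Key step: step 5

Assumption: tert-butyl 2-methylbut-3-en-2-yl carbonate (5) is taken as a catalogue reagent; otherwise it is one operation from 2-methylbut-3-en-2-ol and Boc2O.
Remark: the target has no stereocenter and no configurable double bond, so no step needs stereocontrol.

Step 1
Reactants: 1 5-bromobenzene-1,3-diol; 2 3-methylbut-2-enal
Product: 4 7-bromo-2,2-dimethyl-2H-chromen-5-ol, via ortho-quinone methide 3 (not isolated)
Conditions: ethylenediammonium diacetate (10 mol %), toluene, 110 °C, 2 (1.1 equiv) added slowly
Reagents that add atoms: none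
Why: Amine-salt-catalysed Knoevenagel-type condensation at the resorcinol carbon flanked by both hydroxyls (the site 5-substituted resorcinols normally use with enals) should give ortho-quinone methide 3, which closes by oxa-6π electrocyclisation (formal [3+3] chromene annulation); no stereocenter is formed.

Step 2
Reactants: 4 7-bromo-2,2-dimethyl-2H-chromen-5-ol; 5 tert-butyl 2-methylbut-3-en-2-yl carbonate
Product: 6 7-bromo-2,2-dimethyl-5-[(2-methylbut-3-en-2-yl)oxy]-2H-chromene
Conditions: 5 (1.5 equiv), Pd(PPh3)4 (3 mol %), 4 Å MS, THF, 0 °C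
Reagents that add atoms: none
Why: Tsuji–Trost O-allylation: Pd(0) ionises the tertiary carbonate with loss of CO2, the tert-butoxide set free deprotonates the phenol, and the phenoxide attacks the more substituted terminus of the 1,1-dimethyl-π-allyl complex under kinetic control at 0 °C, while the electron-rich aryl bromide should not add to Pd(PPh3)4 at this temperature.

Step 3
Reactants: 6 7-bromo-2,2-dimethyl-5-[(2-methylbut-3-en-2-yl)oxy]-2H-chromene
Product: 8 7-bromo-2,2-dimethyl-6-(3-methylbut-2-en-1-yl)-2H-chromen-5-ol, via cyclohexadienone 7 (not isolated)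
Conditions: xylenes (degassed), BHT (cat.), 130 °C
Reagents that add atoms: none
Why: Aromatic Claisen rearrangement ([3,3]-sigmatropic shift, eased by the gem-dimethyl group) can only end at C6, the one unsubstituted ortho carbon (C4a is the ring fusion), and dienone 7 tautomerises irreversibly to the phenol with the allyl unit inverted to the linear prenyl group; the transient C6 stereocenter of 7 is lost on enolisation.

Step 4
Reactants: 8 7-bromo-2,2-dimethyl-6-(3-methylbut-2-en-1-yl)-2H-chromen-5-ol; 9 4,4,5,5-tetramethyl-2-vinyl-1,3,2-dioxaborolane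
Product: 10 7-ethenyl-2,2-dimethyl-6-(3-methylbut-2-en-1-yl)-2H-chromen-5-ol
Conditions: 9 (1.5 equiv), Pd(OAc)2 (3 mol %), SPhos (6 mol %), K3PO4, dioxane/H2O, 80 °C
Reagents that add atoms: none
Why: Suzuki–Miyaura vinylation, in which the bulky electron-rich SPhos ligand allows oxidative addition to the ortho-substituted, phenoxide-bearing aryl bromide and aqueous phosphate activates the vinyl boronate; the prenyl and pyran alkenes should not react with Pd(0).

Step 5
Reactants: 10 7-ethenyl-2,2-dimethyl-6-(3-methylbut-2-en-1-yl)-2H-chromen-5-ol; 11 9-borabicyclo[3.3.1]nonane (9-BBN-H); 12 4-iodophenol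
Product: 14 7-[2-(4-hydroxyphenyl)ethyl]-2,2-dimethyl-6-(3-methylbut-2-en-1-yl)-2H-chromen-5-ol, via alkylborane borinate 13 (not isolated)
Conditions: 11 (2.2 equiv, 0.5 M in THF), THF, 0 °C to rt; then 12, PdCl2(dppf)·CH2Cl2 (5 mol %), 3 M aq. K3PO4, DMF, 60 °C
Reagents that add atoms: none
Why: One equivalent of 11 is consumed by the C5 hydroxyl (B–O bond, loss of H2) and a second adds syn through a four-centre transition state across the C7 vinyl group with boron on the terminal carbon, giving 13; aqueous phosphate then hydrolyses the B–O bond and forms the alkyl borate, whose primary alkyl group is transferred to the arylpalladium(II) iodide formed from 12, and reductive elimination forges the CH2–aryl bond. The closest known reaction type is the one-pot hydroboration/B-alkyl Suzuki–Miyaura coupling. No ring is closed and no stereocenter is formed. The step needs chemoselectivity among three alkenes and anti-Markovnikov regioselectivity: the bulky 9-BBN should react far faster with the monosubstituted vinyl group than with the trisubstituted prenyl alkene on C6 or the C3=C4 bond next to the quaternary C2, and both the aryl ring and the ortho prenyl group steer boron to the terminal carbon. The charge of 11 is limited to what the hydroxyl and the vinyl group consume so that no hydride is left for the other alkenes, and the wide-bite-angle dppf ligand should let reductive elimination outrun β-hydride elimination.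

Compound list
1 | 5-bromobenzene-1,3-diol | Oc1cc(O)cc(Br)c1 | starting material
2 | 3-methylbut-2-enal | CC(C)=CC=O | starting material
3 | 5-bromo-3-hydroxy-2-(3-methylbut-2-en-1-ylidene)cyclohexa-3,5-dien-1-one (ortho-quinone methide, exocyclic alkene geometry not defined, not isolated) | CC(C)=CC=C1C(=O)C=C(Br)C=C1O | intermediate
4 | 7-bromo-2,2-dimethyl-2H-chromen-5-ol | CC1(C)C=Cc2c(O)cc(Br)cc2O1 | intermediate
5 | tert-butyl 2-methylbut-3-en-2-yl carbonate | CC(C)(C)OC(=O)OC(C)(C)C=C | starting material
6 | 7-bromo-2,2-dimethyl-5-[(2-methylbut-3-en-2-yl)oxy]-2H-chromene | CC1(C)C=Cc2c(OC(C)(C)C=C)cc(Br)cc2O1 | intermediate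
7 | 7-bromo-2,2-dimethyl-6-(3-methylbut-2-en-1-yl)-2H-chromen-5(6H)-one (racemic, not isolated) | O=C1C(CC=C(C)C)C(Br)=CC2=C1C=CC(C)(C)O2 | intermediate
8 | 7-bromo-2,2-dimethyl-6-(3-methylbut-2-en-1-yl)-2H-chromen-5-ol | CC(C)=CCc1c(Br)cc2c(c1O)C=CC(C)(C)O2 | intermediate
9 | 4,4,5,5-tetramethyl-2-vinyl-1,3,2-dioxaborolane (vinylboronic acid pinacol ester) | C=CB1OC(C)(C)C(C)(C)O1 | starting material
10 | 7-ethenyl-2,2-dimethyl-6-(3-methylbut-2-en-1-yl)-2H-chromen-5-ol | CC(C)=CCc1c(C=C)cc2c(c1O)C=CC(C)(C)O2 | intermediate
11 | 9-borabicyclo[3.3.1]nonane (9-BBN-H, used as its THF solution) | [H]B1C2CCCC1CCC2 | starting material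
12 | 4-iodophenol | Oc1ccc(I)cc1 | starting material
13 | 9-{2-[5-(9-borabicyclo[3.3.1]nonan-9-yloxy)-2,2-dimethyl-6-(3-methylbut-2-en-1-yl)-2H-chromen-7-yl]ethyl}-9-borabicyclo[3.3.1]nonane (not isolated) | CC(C)=CCc1c(CCB3C4CCCC3CCC4)cc2c(c1OB5C6CCCC5CCC6)C=CC(C)(C)O2 | intermediate
14 | 7-[2-(4-hydroxyphenyl)ethyl]-2,2-dimethyl-6-(3-methylbut-2-en-1-yl)-2H-chromen-5-ol | CC(C)=CCc1c(CCc2ccc(O)cc2)cc2c(c1O)C=CC(C)(C)O2 | target

Total step count: 5
Longest linear sequence: 5 steps (1 → 4 → 6 → 8 → 10 → 14)

Steps most likely to fail

Step 5. The hindered C5 hydroxyl may take up hydride more slowly than planned, so that surplus 9-BBN hydroborates the prenyl or pyran alkene. The two phenoxides may also slow oxidative addition and transmetalation, so that protodeboronation or β-hydride elimination of the alkyl group takes over. The fallback gives up the protecting-group-free endgame for a masked one. It sets out from 10 and comes back at 14. Silylation of 10 (TBSCl, imidazole, DMF) gives tert-butyl{[7-ethenyl-2,2-dimethyl-6-(3-methylbut-2-en-1-yl)-2H-chromen-5-yl]oxy}dimethylsilane F1. With no O–H left, 1.1 equiv of 11 suffices and gives 9-{2-[5-(tert-butyldimethylsilyloxy)-2,2-dimethyl-6-(3-methylbut-2-en-1-yl)-2H-chromen-7-yl]ethyl}-9-borabicyclo[3.3.1]nonane F2. This is coupled in the same flask with commercial tert-butyl(4-iodophenoxy)dimethylsilane (PdCl2(dppf), K3PO4·H2O, THF, 50 °C) to the bis(silyl ether) tert-butyl(4-{2-[5-(tert-butyldimethylsilyloxy)-2,2-dimethyl-6-(3-methylbut-2-en-1-yl)-2H-chromen-7-yl]ethyl}phenoxy)dimethylsilane F3. TBAF in THF then removes both silyl groups and gives 14.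

Step 1. Condensation may occur at the ring carbon between a hydroxyl and the bromine instead of the carbon between the two hydroxyls, and a second annulation on the remaining phenol or oligomerisation of the quinone methide may consume material. The fallback fixes the site by symmetry. It sets out from 1 and comes back at 4. Methoxymethylation (MOMCl, i-Pr2NEt, CH2Cl2) gives 1-bromo-3,5-bis(methoxymethoxy)benzene F4. LDA (THF, −78 °C) removes the proton between the two MOM ethers and DMF gives 4-bromo-2,6-bis(methoxymethoxy)benzaldehyde F5. Addition of 2-methylprop-1-enylmagnesium bromide gives racemic 1-[4-bromo-2,6-bis(methoxymethoxy)phenyl]-3-methylbut-2-en-1-ol F6. HCl in methanol then removes both MOM groups and ionises the allylic benzylic alcohol to the same ortho-quinone methide 3, which closes to 4; either hydroxyl gives the same chromene.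

Step 3. On heating, the tertiary allyl ether may fragment back to phenol 4 with loss of isoprene, or rearrange through the blocked ring-fusion carbon to the para position C8 with a reverse-prenyl group, or the ortho-prenyl phenol formed may cyclise onto its own alkene. The fallback replaces the O-allylation/rearrangement pair by direct ortho-C-alkylation. It sets out from 4 and comes back at 8. The sodium phenoxide of 4 (NaH, toluene, 0 °C to rt) is treated with 1-bromo-3-methylbut-2-ene; in the non-polar medium the tight ion pair should deliver the prenyl group to C6, the only free ortho carbon. This fallback makes no compound outside the compound list (entry F0).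

Further compounds
F1 | step 5 | tert-butyl{[7-ethenyl-2,2-dimethyl-6-(3-methylbut-2-en-1-yl)-2H-chromen-5-yl]oxy}dimethylsilane | CC(C)=CCc1c(C=C)cc2c(c1O[Si](C)(C)C(C)(C)C)C=CC(C)(C)O2
F2 | step 5 | 9-{2-[5-(tert-butyldimethylsilyloxy)-2,2-dimethyl-6-(3-methylbut-2-en-1-yl)-2H-chromen-7-yl]ethyl}-9-borabicyclo[3.3.1]nonane | CC(C)=CCc1c(CCB3C4CCCC3CCC4)cc2c(c1O[Si](C)(C)C(C)(C)C)C=CC(C)(C)O2
F3 | step 5 | tert-butyl(4-{2-[5-(tert-butyldimethylsilyloxy)-2,2-dimethyl-6-(3-methylbut-2-en-1-yl)-2H-chromen-7-yl]ethyl}phenoxy)dimethylsilane | CC(C)=CCc1c(CCc2ccc(O[Si](C)(C)C(C)(C)C)cc2)cc2c(c1O[Si](C)(C)C(C)(C)C)C=CC(C)(C)O2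
F4 | step 1 | 1-bromo-3,5-bis(methoxymethoxy)benzene | COCOc1cc(Br)cc(OCOC)c1
F5 | step 1 | 4-bromo-2,6-bis(methoxymethoxy)benzaldehyde | COCOc1cc(Br)cc(OCOC)c1C=O
F6 | step 1 | 1-[4-bromo-2,6-bis(methoxymethoxy)phenyl]-3-methylbut-2-en-1-ol (racemic) | COCOc1cc(Br)cc(OCOC)c1C(O)C=C(C)C
F0 | step 3 | none | none
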